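The numbers in the tables come from a simulation from invented constants; scatter was added.

- Turn the question round and ask what Tuesday's run would have to show if the left-handed product's rate followed the catalyst charged, for this flask is Wednesday's run and the two differ in that charge alone, 6 mM against 9 mM.

| setting | Wednesday's | Tuesday's | flask |
|---|---|---|---|
| left-handed substrate | 0.30 M | 0.30 M | 0.30 M |
| right-handed substrate | 0.30 M | 0.30 M | 0.30 M |
| solid reagent | 0.30 M | 0.30 M | 0.300 M |
| catalyst | 6 mM | 9 mM | 6.0 mM |
| added ligand | 12 mM | 12 mM | 12 mM |
| remark | the very flask that is asked about, followed so far | run made earlier |  |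

| run | time / d | left-handed product / % | left-handed substrate / % |
|---|---|---|---|
| Wednesday's | 0.208 | 2 | 50 |
| Wednesday's | 0.625 | 5 | 45 |
| Wednesday's | 1.04 | 8 | 41 |
| Wednesday's | 1.67 | 16 | 35 |
| Wednesday's | 2.50 | 24 | 30 |
| Wednesday's | 3.00 | 26 | 25 |
| Tuesday's | 0.625 | 5 | 43 |
| Tuesday's | 1.25 | 9 | 36 |
| Tuesday's | 2.08 | 17 | 31 |
| Tuesday's | 2.50 | 22 | 27 |
| Tuesday's | 3.00 | 25 | 23 |
| Tuesday's | 4.00 | 29 | 21 |

(each reading ± 1.5 percentage points)

- apparent order in catalyst when 5.0% of the left-handed substrate and right-handed substrate together are converted (percent change of the rate of making left-handed product for one percent more catalyst charged)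

- catalyst is single-handed; left-handed substrate and right-handed substrate are mirror images of each other, charged as a racemate, each of them at the stated concentration
- given per volume of solution although it is solid: solid reagent
- the numbers in the tables scatter with a standard deviation of 1.5 percentage points
- steps that have been proposed: partner + catalyst + left-handed substrate -> catalyst + left-handed product; partner + catalyst + right-handed substrate -> catalyst + right-handed product; catalyst + added ligand <-> idle complex; solid reagent <-> partner
- at the start none of the solid reagent is in solution

- I integrate a constant rate, so left-handed product grows as speed times time, and from Wednesday's reading of 26% at 3.00 d I get the supply speed, the left-handed product made per day in Wednesday's run, 0.0520 M d⁻¹.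
- If the rate went with the catalyst charged, Tuesday's run would read 32.5% at 2.50 d, but it reads 22%, while the unchanged speed gives 21.7%, and a reading scatters by 1.5 percentage points.
- My own reckoning compares the two runs at 3.00 d and reads an order of −0.0967, which I take as about zero, though it is read later than the moment asked about.
- The forecast gives 0.2, higher than my reading, from a rate ratio it puts at about 1.05 to 1.15 between the two runs, and it adds that “the order should be small, though noise is large”.
- The flask gives 0.13, less than the forecast.

    partner + catalyst + left-handed substrate → catalyst + left-handed product (k = 260 M⁻² h⁻¹)
    partner + catalyst + right-handed substrate → catalyst + right-handed product (k = 135 M⁻² h⁻¹)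
    catalyst + added ligand ⇌ idle complex, settled at all times (K = 82.6 M⁻¹)
    solid reagent ⇌ partner, rate k4*(cs4 - [partner]) while solid is left; crystals form when [partner] > cs4 (solubility = 0.130 M, k = 0.0307 h⁻¹)

- At 1.69 d the flask makes partner 1.02 times as fast as it uses it up, each step taken net. At 0.0520 M d⁻¹, the flask would reach its left-handed product of 30.6% in 3.53 d. The same line gives 34.7% for Tuesday's run at 4.00 d, where the reading is 29%.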